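Ring A is disconnected completely. Its free C2' hydroxyl, the C4' and C6' methoxy groups and the carbinol-bearing C1' between C2' and C6' are the pattern that a Danheiser benzannulation of 3-methoxycyclobutenone with a 1-methoxyalkyne delivers. One heating operation forms the C1'–C2', C5'–C6' and C2'–C3' bonds and closes ring A already differentiated, which spares any late sorting of three phloroglucinol oxygens. The alkyne partner is a racemic methoxyethynyl carbinol silyl ether on C5 of a 7-silyloxy-2,2-dimethyl-2H-chromene, whose ring B pattern comes from a propargyl Claisen sequence. One fluoride treatment and one oxidation then finish the benzophenone.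

Key step: step 7

Assumption: cyclobutane-1,3-dione is bought and reacts as its enol tautomer, and every carbinol-bearing intermediate is carried as the racemate because that carbon ends as the achiral ketone carbon. TBS = tert-butyldimethylsilyl, TIPS = triisopropylsilyl.

Step 1
Reactants: 1 3,5-dihydroxybenzaldehyde; 2 3-chloro-3-methylbut-1-yne
Product: 3 3-hydroxy-5-[(2-methylbut-3-yn-2-yl)oxy]benzaldehyde
Conditions: DBU, CuCl2·2H2O (cat.), MeCN, 0 °C; 1 in excess (1.5 equiv)
Reagents that add atoms: none
Why: Copper-catalysed O-propargylation of a phenoxide by a tertiary propargylic chloride is a dependable route to aryl 1,1-dimethylpropargyl ethers, and the excess of the symmetric diol should hold the reaction at the mono-ether while the non-enolisable aldehyde is untouched by DBU at 0 °C.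

Step 2
Reactants: 3 3-hydroxy-5-[(2-methylbut-3-yn-2-yl)oxy]benzaldehyde
Product: 6 7-hydroxy-2,2-dimethyl-2H-chromene-5-carbaldehyde, via allenylphenol 4 (not isolated), via ortho-quinone methide 5 (not isolated)
Conditions: 1,2-dichlorobenzene, 180 °C
Reagents that add atoms: none
Why: Aromatic propargyl Claisen rearrangement, 1,5-hydrogen shift and oxa-6π electrocyclisation build the dimethylpyran ring, and both meta substituents steer the sigmatropic shift to the ring carbon between the ether oxygen and the formyl-bearing carbon (an acceptor favours the adjacent ortho site, a hydroxyl donor the site para to itself), which places the formyl group on C5 and the hydroxyl on C7.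

Step 3
Reactants: 6 7-hydroxy-2,2-dimethyl-2H-chromene-5-carbaldehyde
Product: 7 2,2-dimethyl-7-[(triisopropylsilyl)oxy]-2H-chromene-5-carbaldehyde
Conditions: TIPSCl, imidazole, DMF, rt
Reagents that add atoms: triisopropylsilyl chloride, CC(C)[Si](Cl)(C(C)C)C(C)C
Why: Silylation of a phenol with a silyl chloride and imidazole is routine, and the bulky TIPS ether is chosen because it should resist the lithium bases of step 4 and the heating of step 7 yet leave in the same fluoride step as the carbinol silyl group.

Step 4
Reactants: 7 2,2-dimethyl-7-[(triisopropylsilyl)oxy]-2H-chromene-5-carbaldehyde; 8 2-chloro-1,1-dimethoxyethane (chloroacetaldehyde dimethyl acetal)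
Product: 10 racemic 1-{2,2-dimethyl-7-[(triisopropylsilyl)oxy]-2H-chromen-5-yl}-3-methoxyprop-2-yn-1-ol, via lithium methoxyacetylide 9 (not isolated)
Conditions: 8, LiNEt2 (3 equiv, from Et2NH and n-BuLi), THF, 0 °C; then 7, −78 °C; pH 7 buffer quench; crude 10 used directly
Reagents that add atoms: none
Why: Three equivalents of lithium amide strip methanol and HCl from the chloroacetal and deprotonate the resulting methoxyacetylene, and 1,2-addition of this lithium acetylide to the aryl aldehyde is standard carbonyl alkynylation; the new carbinol stereocentre forms without facial control as the racemate, which is acceptable because it later becomes the ketone carbon.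

Step 5
Reactants: 10 racemic 1-{2,2-dimethyl-7-[(triisopropylsilyl)oxy]-2H-chromen-5-yl}-3-methoxyprop-2-yn-1-ol
Product: 11 racemic 5-{1-[(tert-butyldimethylsilyl)oxy]-3-methoxyprop-2-yn-1-yl}-2,2-dimethyl-7-[(triisopropylsilyl)oxy]-2H-chromene
Conditions: TBSCl, imidazole, DMF, 0 °C to rt; chromatography on Et3N-deactivated silica
Reagents that add atoms: tert-butyldimethylsilyl chloride, CC(C)(C)[Si](C)(C)Cl
Why: Silyl ether formation with TBSCl and imidazole stays basic throughout, so it caps the secondary carbinol (configuration untouched, still racemic) without triggering the acid-induced Meyer–Schuster rearrangement of the ynol ether.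

Step 6
Reactants: 12 cyclobutane-1,3-dione
Product: 13 3-methoxycyclobut-2-en-1-one
Conditions: TMSCHN2 (hexanes), MeOH/PhMe, 0 °C
Reagents that add atoms: (trimethylsilyl)diazomethane, C[Si](C)(C)C=[N+]=[N-]
Why: The dione reacts as its strongly acidic enol, a vinylogous carboxylic acid, so O-methylation by the diazoalkane in methanol should proceed as for a carboxylic acid and give the vinylogous methyl ester.

Step 7
Reactants: 11 racemic 5-{1-[(tert-butyldimethylsilyl)oxy]-3-methoxyprop-2-yn-1-yl}-2,2-dimethyl-7-[(triisopropylsilyl)oxy]-2H-chromene; 13 3-methoxycyclobut-2-en-1-one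
Product: 18 racemic 2-{[(tert-butyldimethylsilyl)oxy]{2,2-dimethyl-7-[(triisopropylsilyl)oxy]-2H-chromen-5-yl}methyl}-3,5-dimethoxyphenol, via vinylketene 14 (not isolated), via vinylcyclobutenone 15 (not isolated), via dienylketene 16 (not isolated), via cyclohexadienone 17 (not isolated)
Conditions: 13 (2 equiv), PhMe (1 M), 110 °C, sealed tube
Reagents that add atoms: none
Why: Heating opens 13 by 4π electrocyclic ring opening to vinylketene 14, whose ketene C=C adds in a (2+2) cycloaddition to the electron-rich triple bond of 11 to give 15; a second 4π opening gives dienylketene 16, 6π electrocyclisation gives dienone 17 and tautomerisation gives phenol 18. The closest known reaction type is the Danheiser benzannulation of cyclobutenones with 1-alkoxyalkynes, and the vinylogous-ester character of 13 should only raise the temperature needed for the first ring opening, hence 110 °C. Ring A is closed by the thermally allowed disrotatory 6π electrocyclisation of 16, which forms the C2'–C3' bond after the cycloaddition has formed C1'–C2' and C5'–C6'. No stereocentre is created, and the carbinol centre of 11 passes through unchanged as the racemate. The step needs one regiochemical outcome, bonding of the ketene carbonyl carbon to the alkyne carbon that carries the carbinol, and this is secured by the methoxy group, which makes exactly that carbon (β to oxygen) the nucleophilic terminus of the ynol ether, so the hydroxyl ends on C2' and the methoxy groups on C4' and C6'. Chemoselectivity rests on the ynol ether being far more nucleophilic than the chromene alkene, while both silyl ethers and the methyl-capped ynol ether (no retro-ene pathway) should tolerate the heat.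

Step 8
Reactants: 18 racemic 2-{[(tert-butyldimethylsilyl)oxy]{2,2-dimethyl-7-[(triisopropylsilyl)oxy]-2H-chromen-5-yl}methyl}-3,5-dimethoxyphenol
Product: 19 racemic 2-[hydroxy(7-hydroxy-2,2-dimethyl-2H-chromen-5-yl)methyl]-3,5-dimethoxyphenol
Conditions: TBAF (3 equiv), THF, 0 °C to rt; pH 7 buffer work-up; crude 19 used directly
Reagents that add atoms: none
Why: Fluoride-mediated cleavage of silicon–oxygen bonds removes the aryl TIPS and the secondary TBS group in one operation under basic conditions, which avoid acid-induced ionisation of the electron-rich benzhydrol.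

Step 9
Reactants: 19 racemic 2-[hydroxy(7-hydroxy-2,2-dimethyl-2H-chromen-5-yl)methyl]-3,5-dimethoxyphenol
Product: 20 (2-hydroxy-4,6-dimethoxyphenyl)(7-hydroxy-2,2-dimethyl-2H-chromen-5-yl)methanone
Conditions: activated MnO2 (excess), EtOAc, rt
Reagents that add atoms: none
Why: Activated MnO2 oxidises doubly benzylic alcohols selectively in the presence of free phenols and the chromene alkene, the racemic carbinol centre is erased, and the resulting ketone is stabilised by the hydrogen bond from the C2' hydroxyl.

Compound list
1 | 3,5-dihydroxybenzaldehyde | O=Cc1cc(O)cc(O)c1 | starting material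
2 | 3-chloro-3-methylbut-1-yne | C#CC(C)(C)Cl | starting material
3 | 3-hydroxy-5-[(2-methylbut-3-yn-2-yl)oxy]benzaldehyde | C#CC(C)(C)Oc1cc(O)cc(C=O)c1 | intermediate
4 | 3,5-dihydroxy-2-(3-methylbuta-1,2-dien-1-yl)benzaldehyde (allenylphenol, formed and consumed in the flask) | CC(C)=C=Cc1c(O)cc(O)cc1C=O | intermediate
5 | (6Z)-3-hydroxy-6-(3-methylbut-2-en-1-ylidene)-5-oxocyclohexa-1,3-diene-1-carbaldehyde (ortho-quinone methide, formed and consumed in the flask) | CC(C)=C/C=C1\C(=O)C=C(O)C=C1C=O | intermediate
6 | 7-hydroxy-2,2-dimethyl-2H-chromene-5-carbaldehyde | CC1(C)C=Cc2c(C=O)cc(O)cc2O1 | intermediate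
7 | 2,2-dimethyl-7-[(triisopropylsilyl)oxy]-2H-chromene-5-carbaldehyde | CC(C)[Si](Oc1cc(C=O)c2C=CC(C)(C)Oc2c1)(C(C)C)C(C)C | intermediate
8 | 2-chloro-1,1-dimethoxyethane (chloroacetaldehyde dimethyl acetal) | COC(CCl)OC | starting material
9 | lithium methoxyacetylide (formed and consumed in the flask) | [Li]C#COC | intermediate
10 | racemic 1-{2,2-dimethyl-7-[(triisopropylsilyl)oxy]-2H-chromen-5-yl}-3-methoxyprop-2-yn-1-ol | COC#CC(O)c1cc(O[Si](C(C)C)(C(C)C)C(C)C)cc2c1C=CC(C)(C)O2 | intermediate
11 | racemic 5-{1-[(tert-butyldimethylsilyl)oxy]-3-methoxyprop-2-yn-1-yl}-2,2-dimethyl-7-[(triisopropylsilyl)oxy]-2H-chromene | COC#CC(O[Si](C)(C)C(C)(C)C)c1cc(O[Si](C(C)C)(C(C)C)C(C)C)cc2c1C=CC(C)(C)O2 | intermediate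
12 | cyclobutane-1,3-dione | O=C1CC(=O)C1 | starting material
13 | 3-methoxycyclobut-2-en-1-one | COC1=CC(=O)C1 | intermediate
14 | 3-methoxybuta-1,3-dien-1-one (vinylketene, formed and consumed in the flask) | C=C(OC)C=C=O | intermediate
15 | 2-{(TBS-oxy)[2,2-dimethyl-7-(TIPS-oxy)-2H-chromen-5-yl]methyl}-3-methoxy-4-(1-methoxyethenyl)cyclobut-2-en-1-one (mixture of racemic diastereomers, formed and consumed in the flask) | COC(=C)C1C(=O)C(C(O[Si](C)(C)C(C)(C)C)c2cc(O[Si](C(C)C)(C(C)C)C(C)C)cc3c2C=CC(C)(C)O3)=C1OC | intermediate
16 | racemic (3E)-2-{(TBS-oxy)[2,2-dimethyl-7-(TIPS-oxy)-2H-chromen-5-yl]methyl}-3,5-dimethoxyhexa-1,3,5-trien-1-one (dienylketene, formed and consumed in the flask) | C=C(OC)/C=C(/OC)C(=C=O)C(O[Si](C)(C)C(C)(C)C)c1cc(O[Si](C(C)C)(C(C)C)C(C)C)cc2c1C=CC(C)(C)O2 | intermediate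
17 | racemic 2-{(TBS-oxy)[2,2-dimethyl-7-(TIPS-oxy)-2H-chromen-5-yl]methyl}-3,5-dimethoxycyclohexa-2,4-dien-1-one (formed and consumed in the flask) | COC1=CC(OC)=C(C(O[Si](C)(C)C(C)(C)C)c2cc(O[Si](C(C)C)(C(C)C)C(C)C)cc3c2C=CC(C)(C)O3)C(=O)C1 | intermediate
18 | racemic 2-{[(tert-butyldimethylsilyl)oxy]{2,2-dimethyl-7-[(triisopropylsilyl)oxy]-2H-chromen-5-yl}methyl}-3,5-dimethoxyphenol | COc1cc(O)c(C(O[Si](C)(C)C(C)(C)C)c2cc(O[Si](C(C)C)(C(C)C)C(C)C)cc3c2C=CC(C)(C)O3)c(OC)c1 | intermediate
19 | racemic 2-[hydroxy(7-hydroxy-2,2-dimethyl-2H-chromen-5-yl)methyl]-3,5-dimethoxyphenol | COc1cc(O)c(C(O)c2cc(O)cc3c2C=CC(C)(C)O3)c(OC)c1 | intermediate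
20 | (2-hydroxy-4,6-dimethoxyphenyl)(7-hydroxy-2,2-dimethyl-2H-chromen-5-yl)methanone (achiral) | COc1cc(O)c(C(=O)c2cc(O)cc3c2C=CC(C)(C)O3)c(OC)c1 | target

Total step count: 9.
Longest linear sequence: 8 steps (steps 1, 2, 3, 4, 5, 7, 8 and 9, from 1 to 20); step 6 is a one-step side branch.

Steps most likely to fail

Step 7. Ring opening of the vinylogous-ester cyclobutenone may be slow. At the temperature then needed, the vinylketene may dimerise or acylate the product phenol faster than the hindered alkyne intercepts it. Thermal loss of silanol from the ortho-hydroxy benzhydryl silyl ether could erode the product further. The fallback abandons the benzannulation, brings ring A in ready-made, sets out from aldehyde 7 and returns to the route at target 20. Commercial 3,5-dimethoxyphenol is protected with MOMCl and i-Pr2NEt as 1,3-dimethoxy-5-(methoxymethoxy)benzene F1. n-BuLi with TMEDA in THF at 0 °C should lithiate the position between the MOM ether and a methoxy group, giving [2,4-dimethoxy-6-(methoxymethoxy)phenyl]lithium F2. Addition to 7 at −78 °C should give racemic [2,4-dimethoxy-6-(methoxymethoxy)phenyl]{2,2-dimethyl-7-[(triisopropylsilyl)oxy]-2H-chromen-5-yl}methanol F3. Dess–Martin periodinane buffered with NaHCO3 should oxidise it to [2,4-dimethoxy-6-(methoxymethoxy)phenyl]{2,2-dimethyl-7-[(triisopropylsilyl)oxy]-2H-chromen-5-yl}methanone F4. TBAF then frees the ring B phenol to give [2,4-dimethoxy-6-(methoxymethoxy)phenyl](7-hydroxy-2,2-dimethyl-2H-chromen-5-yl)methanone F5, and warm methanolic HCl removes the MOM group to deliver 20.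

Step 4. The methoxyethynyl carbinol may undergo acid-triggered Meyer–Schuster rearrangement to the α,β-unsaturated methyl ester during quench, concentration or storage, and elimination of the chloroacetal to the acetylide may be incomplete. In the fallback the free carbinol is never released. Setting out again from 7, the lithium alkoxide formed on addition of 9 is silylated in the same flask (TBSCl with DMF as co-solvent, −78 °C to rt) before any protic work-up. The sequence returns to the route at 11 and bypasses 10; no compound outside the list is made (entry F0).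

Step 9. The electron-rich ortho-hydroxy benzhydrol may ionise to an ortho-quinone methide on the oxide surface or on handling, and the two free phenols may couple oxidatively in competition with carbinol oxidation. The fallback inverts the order of oxidation and deprotection, setting out from 18 and returning at 20. DDQ in CH2Cl2/pH 7 buffer should convert the activated benzhydryl silyl ether of 18 directly into the ketone by benzylic hydride abstraction and loss of the silyl group, the known oxidative desilylation of electron-rich benzylic silyl ethers. This gives (2-hydroxy-4,6-dimethoxyphenyl){2,2-dimethyl-7-[(triisopropylsilyl)oxy]-2H-chromen-5-yl}methanone F6, whose hydrogen-bonded phenol no longer ionises. TBAF then removes the aryl silyl ether to give 20 without triol 19 being formed.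

Further compounds
F1 | step 7 | 1,3-dimethoxy-5-(methoxymethoxy)benzene | COCOc1cc(OC)cc(OC)c1
F2 | step 7 | [2,4-dimethoxy-6-(methoxymethoxy)phenyl]lithium | [Li]c1c(OC)cc(OC)cc1OCOC
F3 | step 7 | racemic [2,4-dimethoxy-6-(methoxymethoxy)phenyl]{2,2-dimethyl-7-[(triisopropylsilyl)oxy]-2H-chromen-5-yl}methanol | COCOc1cc(OC)cc(OC)c1C(O)c1cc(O[Si](C(C)C)(C(C)C)C(C)C)cc2c1C=CC(C)(C)O2
F4 | step 7 | [2,4-dimethoxy-6-(methoxymethoxy)phenyl]{2,2-dimethyl-7-[(triisopropylsilyl)oxy]-2H-chromen-5-yl}methanone | COCOc1cc(OC)cc(OC)c1C(=O)c1cc(O[Si](C(C)C)(C(C)C)C(C)C)cc2c1C=CC(C)(C)O2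
F5 | step 7 | [2,4-dimethoxy-6-(methoxymethoxy)phenyl](7-hydroxy-2,2-dimethyl-2H-chromen-5-yl)methanone | COCOc1cc(OC)cc(OC)c1C(=O)c1cc(O)cc2c1C=CC(C)(C)O2
F0 | step 4 | none | none
F6 | step 9 | (2-hydroxy-4,6-dimethoxyphenyl){2,2-dimethyl-7-[(triisopropylsilyl)oxy]-2H-chromen-5-yl}methanone | COc1cc(O)c(C(=O)c2cc(O[Si](C(C)C)(C(C)C)C(C)C)cc3c2C=CC(C)(C)O3)c(OC)c1
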